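**Retrosynthetic overview**

- The target comes from its tris-MOM ether, a (2S)-flavanone. That flavanone comes from the flat flavone by copper hydride asymmetric 1,4-reduction, so C2 is set last and by the catalyst.
- Ring C of the flavone is closed at O1–C2 by 6-endo addition–elimination, after amine addition to an ynone and chelation-selective unmasking of the one oxygen beside the ketone.
- The strategy rests on one feature: C4 is a lone carbonyl carbon between C4a of the fully substituted ring A and the C3–C2–ring B unit. The ynone is therefore cut into a ring A iodide (iodine at C4a), CO (C4) and a ring B arylacetylene (C3, C2), joined by carbonylative Sonogashira coupling, which forms C4a–C4 and C4–C3.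
- The ring A iodide comes from 5-methoxyresorcinol: bis-MOM ether, silyl block at the future C8, directed lithiation and β-propiolactone opening at the future C6, Evans prenylation (side-chain stereocentre), MeMgBr, directed lithiation/iodination at the future C4a, desilylation. The alkyne comes from 2,4-dihydroxybenzaldehyde by MOM protection and Ohira–Bestmann homologation.
- Ring order: rings A and B are bought as arenes; ring C is the only ring formed (step 14) and is reduced to the flavanone in step 15.

Key step: step 12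

Assumption: (S)-DTBM-SEGPHOS is written as the ligand enantiomer that delivers hydride to the C2 face leading to (2S); the sense is to be checked on a simple 2-arylchromone and the (R)-ligand taken if it proves opposite.

**Route**

Step 1
Reactants: 1 5-methoxyresorcinol
Product: 2 1-methoxy-3,5-bis(methoxymethoxy)benzene
Conditions: NaH (2.4 equiv), MOMCl (2.4 equiv), DMF, 0 °C → rt
Reagents that add atoms: chloromethyl methyl ether, COCCl
Why: Williamson etherification of both phenoxides with the reactive chloromethyl ether gives the bis-acetal, whose two MOM-oxy groups are the directing groups for the lithiations that follow.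

Step 2
Reactants: 2 1-methoxy-3,5-bis(methoxymethoxy)benzene
Product: 4 [4-methoxy-2,6-bis(methoxymethoxy)phenyl]trimethylsilane, via aryllithium 3 (not isolated)
Conditions: n-BuLi (1.1 equiv), THF, 0 °C; Me3SiCl, −78 °C → rt
Reagents that add atoms: chlorotrimethylsilane, C[Si](C)(C)Cl
Why: Directed ortho-metalation takes the hydrogen flanked by the two MOM-oxy groups, the strongest cooperative directing pair, and silylation blocks this carbon, which has to end as the unsubstituted C8.

Step 3
Reactants: 4 [4-methoxy-2,6-bis(methoxymethoxy)phenyl]trimethylsilane; 5 β-propiolactone (oxetan-2-one)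
Product: 8 3-[6-methoxy-2,4-bis(methoxymethoxy)-3-(trimethylsilyl)phenyl]propanoic acid, via aryllithium 6 (not isolated), via Grignard reagent 7 (not isolated)
Conditions: s-BuLi (1.2 equiv), THF, −78 → −30 °C; MgBr2·OEt2 (1.3 equiv); CuBr·SMe2 (10 mol%), 5, −30 → 0 °C; aq. NaH2PO4 (pH 4–5)
Reagents that add atoms: none
Why: With the favoured site blocked, directed ortho-metalation can only occur at one of the two equivalent carbons between OMe and OMOM, and the derived aryl Grignard reagent opens the β-lactone at its CH2–O carbon under copper catalysis (SN2 alkyl–oxygen cleavage) to give the 3-arylpropanoic acid, the buffered work-up sparing the acid-labile aryl–silicon bond.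

Step 4
Reactants: 8 3-[6-methoxy-2,4-bis(methoxymethoxy)-3-(trimethylsilyl)phenyl]propanoic acid; 9 (4S)-4-benzyl-1,3-oxazolidin-2-one
Product: 11 (4S)-4-benzyl-3-{3-[6-methoxy-2,4-bis(methoxymethoxy)-3-(trimethylsilyl)phenyl]propanoyl}-1,3-oxazolidin-2-one, via mixed anhydride 10 (not isolated)
Conditions: PivCl, Et3N, THF, −20 °C; then 9, LiCl, rt
Reagents that add atoms: none
Why: N-Acylation of the Evans auxiliary through the pivalic mixed anhydride under the mild Et3N/LiCl protocol, the anhydride being attacked at its less hindered acyl group.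

Step 5
Reactants: 11 (4S)-4-benzyl-3-{3-[6-methoxy-2,4-bis(methoxymethoxy)-3-(trimethylsilyl)phenyl]propanoyl}-1,3-oxazolidin-2-one; 12 1-bromo-3-methylbut-2-ene (prenyl bromide)
Product: 14 (4S)-4-benzyl-3-[(2S)-2-{[6-methoxy-2,4-bis(methoxymethoxy)-3-(trimethylsilyl)phenyl]methyl}-5-methylhex-4-enoyl]-1,3-oxazolidin-2-one, via sodium enolate 13 (not isolated)
Conditions: NaN(SiMe3)2 (1.1 equiv), THF, −78 °C; 12 (3 equiv), −78 → −40 °C
Reagents that add atoms: none
Why: Evans asymmetric alkylation, in which the chelated sodium (Z)-enolate is attacked by the allylic bromide at its primary carbon on the face opposite the benzyl group of the (4S)-auxiliary, which sets the (S) side-chain stereocentre.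

Step 6
Reactants: 14 (4S)-4-benzyl-3-[(2S)-2-{[6-methoxy-2,4-bis(methoxymethoxy)-3-(trimethylsilyl)phenyl]methyl}-5-methylhex-4-enoyl]-1,3-oxazolidin-2-one
Product: 15 methyl (2S)-2-{[6-methoxy-2,4-bis(methoxymethoxy)-3-(trimethylsilyl)phenyl]methyl}-5-methylhex-4-enoate
Conditions: NaOMe (1.5 equiv), MeOH/THF, 0 °C
Reagents that add atoms: sodium methoxide, C[O-].[Na+]
Why: Transesterification by methoxide at the exocyclic imide carbonyl releases the recoverable auxiliary, and the short exposure at 0 °C should leave the α-centre of the less acidic ester untouched.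

Step 7
Reactants: 15 methyl (2S)-2-{[6-methoxy-2,4-bis(methoxymethoxy)-3-(trimethylsilyl)phenyl]methyl}-5-methylhex-4-enoate
Product: 17 (3S)-3-{[6-methoxy-2,4-bis(methoxymethoxy)-3-(trimethylsilyl)phenyl]methyl}-2,6-dimethylhept-5-en-2-ol, via methyl ketone 16 (not isolated)
Conditions: MeMgBr (4 equiv), THF, 0 °C → rt
Reagents that add atoms: methylmagnesium bromide, C[Mg]Br
Why: Double Grignard addition to the ester through the methyl ketone gives the dimethyl carbinol, the addition to the ketone being faster than enolisation towards the hindered α-carbon so that the stereocentre is kept.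

Step 8
Reactants: 17 (3S)-3-{[6-methoxy-2,4-bis(methoxymethoxy)-3-(trimethylsilyl)phenyl]methyl}-2,6-dimethylhept-5-en-2-ol
Product: 19 (3S)-3-{[3-iodo-2-methoxy-4,6-bis(methoxymethoxy)-5-(trimethylsilyl)phenyl]methyl}-2,6-dimethylhept-5-en-2-ol, via dilithio species 18 (not isolated)
Conditions: n-BuLi (2.3 equiv), THF, −78 → 0 °C; ICH2CH2I (1.3 equiv), −78 °C → rt
Reagents that add atoms: 1,2-diiodoethane, ICCI
Why: After deprotonation of the alcohol, directed ortho-metalation removes the only ring hydrogen left, between OMe and OMOM, and 1,2-diiodoethane transfers iodine to the aryllithium with loss of ethene, which avoids the iodoetherification of the prenyl double bond that elemental iodine could cause.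

Step 9
Reactants: 19 (3S)-3-{[3-iodo-2-methoxy-4,6-bis(methoxymethoxy)-5-(trimethylsilyl)phenyl]methyl}-2,6-dimethylhept-5-en-2-ol
Product: 20 (3S)-3-{[3-iodo-2-methoxy-4,6-bis(methoxymethoxy)phenyl]methyl}-2,6-dimethylhept-5-en-2-ol
Conditions: Bu4NF·3H2O, DMF, 60 °C
Reagents that add atoms: none
Why: Fluoride-induced ipso-protodesilylation, in which attack of fluoride at silicon releases an aryl anion stabilised by its two flanking oxygen substituents that is protonated at once by the water of the reagent, under conditions that leave the iodide, the acetals and the alcohol alone.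

Step 10
Reactants: 21 2,4-dihydroxybenzaldehyde
Product: 22 2,4-bis(methoxymethoxy)benzaldehyde
Conditions: NaH (2.5 equiv), MOMCl (2.5 equiv), DMF, 0 °C → rt
Reagents that add atoms: chloromethyl methyl ether, COCCl
Why: Williamson etherification of both phenoxides, the excess of base and chloromethyl ether being needed for the hydrogen-bonded ortho hydroxyl.

Step 11
Reactants: 22 2,4-bis(methoxymethoxy)benzaldehyde
Product: 23 1-ethynyl-2,4-bis(methoxymethoxy)benzene
Conditions: dimethyl (1-diazo-2-oxopropyl)phosphonate, K2CO3, MeOH, rt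
Reagents that add atoms: dimethyl (1-diazo-2-oxopropyl)phosphonate, CC(=O)C(=[N+]=[N-])P(=O)(OC)OC
Why: Seyferth–Gilbert homologation in the Ohira–Bestmann variant, in which the diazomethylphosphonate anion released by methanolysis adds to the aldehyde and elimination of phosphate, loss of N2 and a 1,2-hydride shift give the terminal alkyne under base mild enough for the MOM ethers.

Step 12
Reactants: 20 (3S)-3-{[3-iodo-2-methoxy-4,6-bis(methoxymethoxy)phenyl]methyl}-2,6-dimethylhept-5-en-2-ol; 24 carbon monoxide; 23 1-ethynyl-2,4-bis(methoxymethoxy)benzene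
Product: 25 3-[2,4-bis(methoxymethoxy)phenyl]-1-{3-[(2S)-2-(2-hydroxypropan-2-yl)-5-methylhex-4-en-1-yl]-2-methoxy-4,6-bis(methoxymethoxy)phenyl}prop-2-yn-1-one
Conditions: PdCl2(PPh3)2 (5 mol%), CuI (2 mol%), Et3N (3 equiv), THF, 24 (5 bar), 40 °C, slow addition of 23
Reagents that add atoms: none
Why: Zerovalent palladium inserts into the C4a–I bond of 20, CO coordinates and migrates into the aryl–palladium bond to give an aroyl complex of divalent palladium, the copper acetylide formed from 23, CuI and Et3N transmetalates, and reductive elimination makes C4–C3 after C4a–C4 to give ynone 25. The closest known reaction is the carbonylative Sonogashira coupling of aryl iodides, which has been run on 2,6-dioxygenated iodoarenes on the way to flavones. No ring closes, because O1 is still an acetal and cannot add to the triple bond, and no stereocentre is formed, the side-chain centre being a spectator. The step needs CO insertion to outrun direct alkynylation and alkyne dimerisation: the electron-rich, doubly ortho-substituted aryl–palladium intermediate transmetalates slowly but migrates readily onto CO, CO is kept in excess and the alkyne is added slowly with exclusion of air. Et3N is used instead of a secondary amine so that nitrogen intercepts neither the aroyl–palladium species nor the ynone, and the tertiary alcohol is too hindered to give an ester.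

Step 13
Reactants: 25 3-[2,4-bis(methoxymethoxy)phenyl]-1-{3-[(2S)-2-(2-hydroxypropan-2-yl)-5-methylhex-4-en-1-yl]-2-methoxy-4,6-bis(methoxymethoxy)phenyl}prop-2-yn-1-one
Product: 26 (2E)-3-[2,4-bis(methoxymethoxy)phenyl]-1-{3-[(2S)-2-(2-hydroxypropan-2-yl)-5-methylhex-4-en-1-yl]-2-methoxy-4,6-bis(methoxymethoxy)phenyl}-3-(pyrrolidin-1-yl)prop-2-en-1-one
Conditions: pyrrolidine (3 equiv), EtOH, rt → 40 °C
Reagents that add atoms: pyrrolidine, C1CCNC1
Why: Aza-Michael addition of the secondary amine to the ynone gives the vinylogous amide (double-bond geometry without consequence), which protects the triple bond from halide addition and from 5-exo closure to an aurone and turns C2 into a centre for addition–elimination.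

Step 14
Reactants: 26 (2E)-3-[2,4-bis(methoxymethoxy)phenyl]-1-{3-[(2S)-2-(2-hydroxypropan-2-yl)-5-methylhex-4-en-1-yl]-2-methoxy-4,6-bis(methoxymethoxy)phenyl}-3-(pyrrolidin-1-yl)prop-2-en-1-one
Product: 28 2-[2,4-bis(methoxymethoxy)phenyl]-6-[(2S)-2-(2-hydroxypropan-2-yl)-5-methylhex-4-en-1-yl]-5-methoxy-7-(methoxymethoxy)-4H-chromen-4-one, via hydroxy enaminone 27 (not isolated)
Conditions: MgBr2·OEt2 (3 equiv), Et2O/PhMe, 0 °C → rt; aq. NH4Cl
Reagents that add atoms: none
Why: Chelation-controlled Lewis acid cleavage, in which magnesium held between the enaminone carbonyl oxygen and the ortho acetal oxygen cleaves only this MOM ether (MgBr2 does not cleave the ortho methyl ether and the three other MOM ethers have no chelating neighbour), after which the phenoxide closes ring C by 6-endo addition to C2 and elimination of pyrrolidine.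

Step 15
Reactants: 28 2-[2,4-bis(methoxymethoxy)phenyl]-6-[(2S)-2-(2-hydroxypropan-2-yl)-5-methylhex-4-en-1-yl]-5-methoxy-7-(methoxymethoxy)-4H-chromen-4-one
Product: 30 (2S)-2-[2,4-bis(methoxymethoxy)phenyl]-6-[(2S)-2-(2-hydroxypropan-2-yl)-5-methylhex-4-en-1-yl]-5-methoxy-7-(methoxymethoxy)-2,3-dihydro-4H-chromen-4-one, via silyl enol ether 29 (not isolated)
Conditions: Cu(OAc)2·H2O (5 mol%), (S)-DTBM-SEGPHOS (5.5 mol%), (EtO)2MeSiH (4 equiv), PhMe, 0 °C → rt; then 1 M aq. HCl, THF, 0 °C
Reagents that add atoms: none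
Why: Copper hydride-catalysed asymmetric conjugate reduction as known for 2-substituted chromones and other β,β-disubstituted enones, in which the bisphosphine-ligated CuH delivers hydride to one face of C2 under control of the chiral ligand to set (2S), the enolate is trapped as the silyl enol ether that blocks over-reduction and retro-oxa-Michael opening, and cold dilute acid releases the ketone and any silyl ether formed at the tertiary alcohol.

Step 16
Reactants: 30 (2S)-2-[2,4-bis(methoxymethoxy)phenyl]-6-[(2S)-2-(2-hydroxypropan-2-yl)-5-methylhex-4-en-1-yl]-5-methoxy-7-(methoxymethoxy)-2,3-dihydro-4H-chromen-4-one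
Product: 31 (2S)-2-(2,4-dihydroxyphenyl)-7-hydroxy-6-[(2S)-2-(2-hydroxypropan-2-yl)-5-methylhex-4-en-1-yl]-5-methoxy-2,3-dihydro-4H-chromen-4-one
Conditions: HCl (1.25 M in MeOH), THF, rt
Reagents that add atoms: none
Why: Acid-catalysed acetal methanolysis of the three aryl MOM ethers, run dilute and at room temperature because flavanones hold their C2 configuration in acid while ionisation of the tertiary alcohol (to a chroman or a methyl ether) and protonation of the prenyl double bond are much slower than acetal cleavage.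

**Compound list**

1 | 5-methoxyresorcinol | COc1cc(O)cc(O)c1 | starting material
2 | 1-methoxy-3,5-bis(methoxymethoxy)benzene | COCOc1cc(OC)cc(OCOC)c1 | intermediate
3 | [4-methoxy-2,6-bis(methoxymethoxy)phenyl]lithium | [Li]c1c(OCOC)cc(OC)cc1OCOC | intermediate
4 | [4-methoxy-2,6-bis(methoxymethoxy)phenyl]trimethylsilane | COCOc1cc(OC)cc(OCOC)c1[Si](C)(C)C | intermediate
5 | β-propiolactone (oxetan-2-one) | O=C1CCO1 | starting material
6 | [6-methoxy-2,4-bis(methoxymethoxy)-3-(trimethylsilyl)phenyl]lithium | [Li]c1c(OC)cc(OCOC)c([Si](C)(C)C)c1OCOC | intermediate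
7 | bromo[6-methoxy-2,4-bis(methoxymethoxy)-3-(trimethylsilyl)phenyl]magnesium | Br[Mg]c1c(OC)cc(OCOC)c([Si](C)(C)C)c1OCOC | intermediate
8 | 3-[6-methoxy-2,4-bis(methoxymethoxy)-3-(trimethylsilyl)phenyl]propanoic acid | OC(=O)CCc1c(OC)cc(OCOC)c([Si](C)(C)C)c1OCOC | intermediate
9 | (4S)-4-benzyl-1,3-oxazolidin-2-one | O=C1OC[C@H](Cc2ccccc2)N1 | starting material
10 | 3-[6-methoxy-2,4-bis(methoxymethoxy)-3-(trimethylsilyl)phenyl]propanoic pivalic anhydride | CC(C)(C)C(=O)OC(=O)CCc1c(OC)cc(OCOC)c([Si](C)(C)C)c1OCOC | intermediate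
11 | (4S)-4-benzyl-3-{3-[6-methoxy-2,4-bis(methoxymethoxy)-3-(trimethylsilyl)phenyl]propanoyl}-1,3-oxazolidin-2-one | O=C1OC[C@H](Cc2ccccc2)N1C(=O)CCc3c(OC)cc(OCOC)c([Si](C)(C)C)c3OCOC | intermediate
12 | 1-bromo-3-methylbut-2-ene (prenyl bromide) | CC(C)=CCBr | starting material
13 | sodium (Z)-enolate of 11 | O=C1OC[C@H](Cc2ccccc2)N1C(/O[Na])=C/Cc3c(OC)cc(OCOC)c([Si](C)(C)C)c3OCOC | intermediate
14 | (4S)-4-benzyl-3-[(2S)-2-{[6-methoxy-2,4-bis(methoxymethoxy)-3-(trimethylsilyl)phenyl]methyl}-5-methylhex-4-enoyl]-1,3-oxazolidin-2-one | O=C1OC[C@H](Cc2ccccc2)N1C(=O)[C@@H](CC=C(C)C)Cc3c(OC)cc(OCOC)c([Si](C)(C)C)c3OCOC | intermediate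
15 | methyl (2S)-2-{[6-methoxy-2,4-bis(methoxymethoxy)-3-(trimethylsilyl)phenyl]methyl}-5-methylhex-4-enoate | COC(=O)[C@@H](CC=C(C)C)Cc1c(OC)cc(OCOC)c([Si](C)(C)C)c1OCOC | intermediate
16 | (3S)-3-{[6-methoxy-2,4-bis(methoxymethoxy)-3-(trimethylsilyl)phenyl]methyl}-6-methylhept-5-en-2-one | CC(=O)[C@@H](CC=C(C)C)Cc1c(OC)cc(OCOC)c([Si](C)(C)C)c1OCOC | intermediate
17 | (3S)-3-{[6-methoxy-2,4-bis(methoxymethoxy)-3-(trimethylsilyl)phenyl]methyl}-2,6-dimethylhept-5-en-2-ol | CC(C)(O)[C@@H](CC=C(C)C)Cc1c(OC)cc(OCOC)c([Si](C)(C)C)c1OCOC | intermediate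
18 | lithium alkoxide/aryllithium (dilithio species) of 17 | [Li]OC(C)(C)[C@@H](CC=C(C)C)Cc1c(OC)c([Li])c(OCOC)c([Si](C)(C)C)c1OCOC | intermediate
19 | (3S)-3-{[3-iodo-2-methoxy-4,6-bis(methoxymethoxy)-5-(trimethylsilyl)phenyl]methyl}-2,6-dimethylhept-5-en-2-ol | CC(C)(O)[C@@H](CC=C(C)C)Cc1c(OC)c(I)c(OCOC)c([Si](C)(C)C)c1OCOC | intermediate
20 | (3S)-3-{[3-iodo-2-methoxy-4,6-bis(methoxymethoxy)phenyl]methyl}-2,6-dimethylhept-5-en-2-ol | CC(C)(O)[C@@H](CC=C(C)C)Cc1c(OC)c(I)c(OCOC)cc1OCOC | intermediate
21 | 2,4-dihydroxybenzaldehyde | O=Cc1ccc(O)cc1O | starting material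
22 | 2,4-bis(methoxymethoxy)benzaldehyde | O=Cc1ccc(OCOC)cc1OCOC | intermediate
23 | 1-ethynyl-2,4-bis(methoxymethoxy)benzene | C#Cc1ccc(OCOC)cc1OCOC | intermediate
24 | carbon monoxide | [C-]#[O+] | starting material
25 | 3-[2,4-bis(methoxymethoxy)phenyl]-1-{3-[(2S)-2-(2-hydroxypropan-2-yl)-5-methylhex-4-en-1-yl]-2-methoxy-4,6-bis(methoxymethoxy)phenyl}prop-2-yn-1-one | COc1c(C(=O)C#Cc2ccc(OCOC)cc2OCOC)c(OCOC)cc(OCOC)c1C[C@H](CC=C(C)C)C(C)(C)O | intermediate
26 | (2E)-3-[2,4-bis(methoxymethoxy)phenyl]-1-{3-[(2S)-2-(2-hydroxypropan-2-yl)-5-methylhex-4-en-1-yl]-2-methoxy-4,6-bis(methoxymethoxy)phenyl}-3-(pyrrolidin-1-yl)prop-2-en-1-one | COc1c(C(=O)/C=C(/N3CCCC3)c2ccc(OCOC)cc2OCOC)c(OCOC)cc(OCOC)c1C[C@H](CC=C(C)C)C(C)(C)O | intermediate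
27 | (2E)-3-[2,4-bis(methoxymethoxy)phenyl]-1-{6-hydroxy-3-[(2S)-2-(2-hydroxypropan-2-yl)-5-methylhex-4-en-1-yl]-2-methoxy-4-(methoxymethoxy)phenyl}-3-(pyrrolidin-1-yl)prop-2-en-1-one (present as its magnesium phenoxide) | COc1c(C(=O)/C=C(/N3CCCC3)c2ccc(OCOC)cc2OCOC)c(O)cc(OCOC)c1C[C@H](CC=C(C)C)C(C)(C)O | intermediate
28 | 2-[2,4-bis(methoxymethoxy)phenyl]-6-[(2S)-2-(2-hydroxypropan-2-yl)-5-methylhex-4-en-1-yl]-5-methoxy-7-(methoxymethoxy)-4H-chromen-4-one | COc1c(C[C@H](CC=C(C)C)C(C)(C)O)c(OCOC)cc2oc(-c3ccc(OCOC)cc3OCOC)cc(=O)c12 | intermediate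
29 | (2S)-2-[2,4-bis(methoxymethoxy)phenyl]-4-{[diethoxy(methyl)silyl]oxy}-6-[(2S)-2-(2-hydroxypropan-2-yl)-5-methylhex-4-en-1-yl]-5-methoxy-7-(methoxymethoxy)-2H-chromene | COc1c(C[C@H](CC=C(C)C)C(C)(C)O)c(OCOC)cc2c1C(O[Si](C)(OCC)OCC)=C[C@@H](c1ccc(OCOC)cc1OCOC)O2 | intermediate
30 | (2S)-2-[2,4-bis(methoxymethoxy)phenyl]-6-[(2S)-2-(2-hydroxypropan-2-yl)-5-methylhex-4-en-1-yl]-5-methoxy-7-(methoxymethoxy)-2,3-dihydro-4H-chromen-4-one | COc1c(C[C@H](CC=C(C)C)C(C)(C)O)c(OCOC)cc2c1C(=O)C[C@@H](c1ccc(OCOC)cc1OCOC)O2 | intermediate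
31 | (2S)-2-(2,4-dihydroxyphenyl)-7-hydroxy-6-[(2S)-2-(2-hydroxypropan-2-yl)-5-methylhex-4-en-1-yl]-5-methoxy-2,3-dihydro-4H-chromen-4-one | COc1c(C[C@H](CC=C(C)C)C(C)(C)O)c(O)cc2c1C(=O)C[C@@H](c1ccc(O)cc1O)O2 | target

**Step count and risks**

Total step count: 16. Longest linear sequence: 14 steps (steps 1–9, then 12–16); steps 10–11 form the short branch to the alkyne.

Steps most likely to fail, in order of risk:

Step 15. Hydride transfer to C2 of the flavone may be slow, because C2 is the β-carbon of a vinylogous ester and carries an ortho-substituted aryl group. The result would be incomplete conversion, insufficient facial selectivity, or opening of the copper enolate to a chalcone before silyl transfer. The fallback sets out from 28 and gives up catalyst control in the reduction. An achiral copper hydride (Cu(OAc)2·H2O, 1,2-bis(diphenylphosphino)benzene, (Me2SiH)2O, PhMe) should give 30 together with the C2 epimer of 30 F1; the two are diastereomers because of the side-chain centre. A Noyori-type asymmetric transfer hydrogenation (RuCl(p-cymene)(TsDPEN), HCO2H/Et3N, ligand enantiomer matched to the (2R) series) should then reduce only the (2R) epimer to the cis-flavan-4-ol F2. Chromatography removes F2 and leaves 30, where the route is rejoined.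

Step 14. The acetal cleavage may lose site selectivity. The doubly ortho-substituted aryl ketone is twisted and may chelate magnesium poorly, so that the reaction stalls or, on forcing, the other MOM ethers or the tertiary alcohol are attacked. The fallback sets out from 26 and replaces selective unmasking by global unmasking and re-protection. Methanolic HCl (1.25 M, rt) should remove all four MOM groups, and the freed oxygen beside the ketone closes ring C with loss of pyrrolidine to give the trihydroxyflavone F3. The three phenols are then re-protected (MOMCl, K2CO3, acetone), which leaves the tertiary alcohol free and returns to 28.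

Step 12. Direct alkynylation without uptake of CO, or slow oxidative addition at the hindered iodide with dimerisation of the alkyne, may erode the yield of the ynone. The fallback sets out from 20 and 23 and builds the same two bonds by polar chemistry. Iodine–magnesium exchange on 20 (i-PrMgCl·LiCl, 2.2 equiv, THF, 0 °C → rt) should give the arylmagnesium chloride alkoxide F4. Alkyne 23 is deprotonated (n-BuLi, THF, −78 °C) to the lithium acetylide F5, which is formylated with DMF to the arylpropynal F6. Addition of F4 to F6 gives the propargylic alcohol F7 as a mixture of carbinol epimers, and MnO2 (CH2Cl2, rt) oxidises it to 25, where the route is rejoined.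

**Further compounds**

F1 | step 15 | (2R)-2-[2,4-bis(methoxymethoxy)phenyl]-6-[(2S)-2-(2-hydroxypropan-2-yl)-5-methylhex-4-en-1-yl]-5-methoxy-7-(methoxymethoxy)-2,3-dihydro-4H-chromen-4-one (C2 epimer of 30) | COc1c(C[C@H](CC=C(C)C)C(C)(C)O)c(OCOC)cc2c1C(=O)C[C@H](c1ccc(OCOC)cc1OCOC)O2
F2 | step 15 | (2R,4R)-2-[2,4-bis(methoxymethoxy)phenyl]-6-[(2S)-2-(2-hydroxypropan-2-yl)-5-methylhex-4-en-1-yl]-5-methoxy-7-(methoxymethoxy)-3,4-dihydro-2H-chromen-4-ol | COc1c(C[C@H](CC=C(C)C)C(C)(C)O)c(OCOC)cc2c1[C@H](O)C[C@H](c1ccc(OCOC)cc1OCOC)O2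
F3 | step 14 | 2-(2,4-dihydroxyphenyl)-7-hydroxy-6-[(2S)-2-(2-hydroxypropan-2-yl)-5-methylhex-4-en-1-yl]-5-methoxy-4H-chromen-4-one | COc1c(C[C@H](CC=C(C)C)C(C)(C)O)c(O)cc2oc(-c3ccc(O)cc3O)cc(=O)c12
F4 | step 12 | arylmagnesium chloride with chloromagnesium alkoxide derived from 20 | Cl[Mg]c1c(OC)c(C[C@H](CC=C(C)C)C(C)(C)O[Mg]Cl)c(OCOC)cc1OCOC
F5 | step 12 | lithium [2,4-bis(methoxymethoxy)phenyl]acetylide | [Li]C#Cc1ccc(OCOC)cc1OCOC
F6 | step 12 | 3-[2,4-bis(methoxymethoxy)phenyl]prop-2-ynal | O=CC#Cc1ccc(OCOC)cc1OCOC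
F7 | step 12 | 3-[2,4-bis(methoxymethoxy)phenyl]-1-{3-[(2S)-2-(2-hydroxypropan-2-yl)-5-methylhex-4-en-1-yl]-2-methoxy-4,6-bis(methoxymethoxy)phenyl}prop-2-yn-1-ol (both carbinol epimers) | COc1c(C(O)C#Cc2ccc(OCOC)cc2OCOC)c(OCOC)cc(OCOC)c1C[C@H](CC=C(C)C)C(C)(C)O
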